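What was slow in the earlier runs was the target, not the substrate: in Tuesday's run 35.0% of the substrate had gone by 0.833 min, yet the target read 0.6%.

| setting | Saturday's | Thursday's | Tuesday's | south-west | south-east | south |
|---|---|---|---|---|---|---|
| substrate | 2 M | 2 M | 1 M | 2.0 M | 2.0 M | 2.0 M |
| partner | 0.35 equiv | 1.4 equiv | 0.70 equiv | 0.700 equiv | 0.700 equiv | 0.700 equiv |
| temperature | 105 °C | 125 °C | 105 °C |  | 110 °C | 140 °C |
| remark | run made earlier | run made earlier | run made earlier | at 110 °C until 3.0 min, from then on at 140 °C |  |  |
| time |  |  |  | 4.0 min | 4.0 min | 4.0 min |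

Saturday's run (percent of the substrate charged)

| time / min | target / % | substrate / % |
|---|---|---|
| 0.200 | 0 | 88.9 |
| 0.667 | 1.7 | 75.9 |
| 1.00 | 2.7 | 71.4 |
| 2.00 | 3.4 | 66.7 |
| 2.50 | 5.7 | 66.1 |
| 3.00 | 6.2 | 66.2 |

Thursday's run (percent of the substrate charged)

| time / s | target / % | substrate / % |
|---|---|---|
| 10.0 | 4.1 | 33.4 |
| 20.0 | 8.2 | 16.2 |
| 30.0 | 13.8 | 9.4 |
| 60.0 | 20.9 | 2.3 |
| 80.0 | 23.5 | 0.7 |

Tuesday's run (percent of the substrate charged)

| time / min | target / % | substrate / % |
|---|---|---|
| 0.250 | 0 | 85.6 |
| 0.500 | 0.3 | 74.5 |
| 0.833 | 0.6 | 65.0 |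
| 1.50 | 4.6 | 53.4 |
| 3.00 | 8.6 | 41.4 |

(readings scatter by 0.5 percentage points)

- the numbers in the tables scatter by 0.5 percentage points (one standard deviation)

* the best flask by amount of target, in percent of the substrate charged; "all alike" if 1.5 percentage points covers them all (south-west / south-east / south / all alike)
* amount of target at the end, in percent of the substrate charged, south-west
* amount of target at the end, in percent of the substrate charged, south-east
* amount of target at the end, in percent of the substrate charged, south

So I called the substrate gone and not yet target the pool, and I read a target clock k, the target made per minute divided by the pool. Tuesday's readings from 0.833 min to 3.00 min, with a pool of 42.0%, and Thursday's from 10.0 s to 30.0 s, with a pool of 75.6%, gave: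

k at 105 °C = 0.0879 min⁻¹
k at 125 °C = 0.385 min⁻¹
log10 of their ratio = 0.641 decades

Taking log10 k as straight in temperature, I got k at 110 °C = 0.127 min⁻¹ and at 140 °C = 1.17 min⁻¹. The quantity I carried was the clock count n, k times time added up stretch by stretch, which is a Damköhler number for the flask:

Tuesday's, at its last reading: n = 0.264
Thursday's, at its last reading: n = 0.513
south-east: n = 0.509
south-west: n = 1.55
south: n = 4.66

South-east looks nearly like Tuesday's run, with the same equivalents of partner, and its count is twice Tuesday's. So I scaled Tuesday's 8.6% to 16.6% for south-east, setting aside that the [substrate] in south-east was twice Tuesday's.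

Thursday's quotient over its last two readings read 0.103 min⁻¹, a quarter of its early value, so I trusted the scaling no further than Thursday's last count. South's count was ten times that last count, so I gave no number for south, nor for south-west at 1.55.

The forecast did give numbers: 17.8% for south-west, 14.5% for south-east and 18% for south, with south best, holding that “relaxation is fast, so the target reaches the cap”.

    intermediate → decomposed reagent (k = 0.00450 s⁻¹, Ea = 108 kJ mol⁻¹)
    substrate + partner → intermediate (k = 0.0240 M⁻¹ s⁻¹, Ea = 76.0 kJ mol⁻¹)
    target ⇌ isomer of the product (K = 14.0, k = 0.00130 s⁻¹, Ea = 120 kJ mol⁻¹, ΔH = −32.0 kJ mol⁻¹)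
    intermediate → target (k = 0.00260 s⁻¹, Ea = 106 kJ mol⁻¹)
    (constants at 110 °C)

The flasks gave 9.13% in south-west, 16.3% in south-east and 3.36% in south, so south-east held the most. Target fell as the count rose from 0.509 through 1.55 to 4.66, and at 4.00 min south held 21.5% of isomer of the product. The neighbour repeated south-east at 95 °C, where the same line gives k = 0.0420 min⁻¹ and a count of 0.168. Scaling Tuesday's reading by that count gives 5.47%, and the flask gave 6.21%.

The earlier runs and the new flask are calculated for substances that don't exist; scatter was added.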